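**Plan**

1. Retrosynthesis: the ring A lactone oxygen is removed (Baeyer–Villiger transform) and the C17 carbinol returned to a ketone. The bicyclo[2.2.2]octane and cyclopentane are opened together at C8–C13 and C14–C15 (intramolecular Diels–Alder transform) and at C12–CH3, leaving a phthalide phenol linked through C11 to a decalin. The decalin is cut at C11–C12, C9–C11 and C4–CH3, and last at C5–C10 and C2–C3 in one transform.
2. Forward: an acyclic keto dienoyl imide closes ring B and then ring A in one flask. Ring A is taken to the 4,4-dimethyl-Δ1-3-ketone, and a formaldehyde ene reaction adds C11 at C9 and moves the ring B alkene to exocyclic C8=C14. The phthalide is attached at C11; C12-methylation and an intramolecular Diels–Alder reaction build the cyclopentane and the cage. C17 reduction and a Baeyer–Villiger oxidation (seven-membered lactone formed last) finish the route.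
3. Feature that makes the key event possible: in the open chain, C10 is both α to the C1 ketone and allylic to the (Z) C8=C9 bond, so it enolizes first and sits six atoms from C5, the β-carbon of the C3 acyl group. Once C5–C10 has closed ring B, the C2 methyl of the same ketone sits six atoms from the C3 carbonyl and closes ring A.
4. Stereochemistry: C5 from the (R)-oxazolidinone on C3 (expelled in the key step); C10 from the chair-like closure (trans A/B fusion). C9 and C8 come from attack on the α-face of ring B, anti to the C10 methyl. C13 and C15 follow from the suprafacial Diels–Alder reaction through the C9–C11 tether, which also selects the reactive C12 epimer (C12 itself is methylated without facial control). C18 is set by equilibration and C17 by hydride attack anti to C20.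
5. Locants: ring A is C1=C2–C3(=O)–O–C4(CH3)2–C5–C10; ring B is C5–C6–C7–C8–C9–C10; C11 links C9 to C12; the cage is C12, C13, C15–C18 with C14 between C8 and C15; C19H2–O–C20(=O) is the γ-lactone on C13/C18. α is the face of H5, β the face of the C10 methyl.

Key step: step 8

Remark: 8 is taken as a purchasable reagent. Compounds 3, 5–7 and 10–12 are carried as mixtures at the future C1 and C10 (and at the phosphonate carbon), because these centres are erased in steps 6–8.

Step 1
Reactants: 1 3-bromobut-1-yne; 2 acetaldehyde
Product: 3 3-methylpent-4-yn-2-ol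
Conditions: Zn, THF, 0 °C to rt; then H2O
Reagents that add atoms: none
Why: Zinc Barbier propargylation: the allenylzinc from 1 adds through its γ-carbon to the aldehyde and gives the homopropargylic alcohol; the two new centres (future C1 and C10) are left uncontrolled because C1 is oxidized in step 7 and C10 is enolized in step 8.

Step 2
Reactants: 3 3-methylpent-4-yn-2-ol; 4 2-(2-bromoethyl)-1,3-dioxolane
Product: 5 7-(1,3-dioxolan-2-yl)-3-methylhept-4-yn-2-ol
Conditions: n-BuLi (2.1 equiv), THF, −78 °C; then 4, DMPU, −78 °C to rt; then H2O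
Reagents that add atoms: none
Why: The alkoxide–acetylide dianion is alkylated at carbon (acetylide SN2 on a primary bromide), which adds C7–C5 with C5 masked as the dioxolane.

Step 3
Reactants: 5 7-(1,3-dioxolan-2-yl)-3-methylhept-4-yn-2-ol
Product: 6 (Z)-7-(1,3-dioxolan-2-yl)-3,5-dimethylhept-4-en-2-ol
Conditions: Fe(acac)3 (cat.), MeMgBr (excess), THF, −78 to 0 °C; then H2O
Reagents that add atoms: methylmagnesium bromide, C[Mg]Br
Why: Hydroxyl-directed, Fe-catalysed syn-carbomagnesiation of a homopropargylic alcohol: methyl adds to the distal alkyne carbon (C8) and magnesium, held by the alkoxide, to C9, so protonation gives the trisubstituted alkene with C10 and C7 cis.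

Step 4
Reactants: 6 (Z)-7-(1,3-dioxolan-2-yl)-3,5-dimethylhept-4-en-2-ol
Product: 7 (Z)-7-hydroxy-4,6-dimethyloct-4-enal
Conditions: 1 M HCl, THF, rt
Reagents that add atoms: water, O
Why: Acid-catalysed acetal hydrolysis frees the C5 aldehyde.

Step 5
Reactants: 8 2-(diethoxyphosphoryl)propanoic acid; 9 (R)-4-benzyloxazolidin-2-one
Product: 10 (R)-4-benzyl-3-[2-(diethoxyphosphoryl)propanoyl]oxazolidin-2-one
Conditions: t-BuCOCl, Et3N, THF, −20 °C; then 9, LiCl, rt
Reagents that add atoms: none
Why: N-Acylation of the oxazolidinone through the pivalic mixed anhydride gives the chiral Horner–Wadsworth–Emmons reagent.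

Step 6
Reactants: 7 (Z)-7-hydroxy-4,6-dimethyloct-4-enal; 10 (R)-4-benzyl-3-[2-(diethoxyphosphoryl)propanoyl]oxazolidin-2-one
Product: 11 (R)-4-benzyl-3-[(2E,6Z)-9-hydroxy-2,6,8-trimethyldeca-2,6-dienoyl]oxazolidin-2-one
Conditions: LiCl, i-Pr2NEt, MeCN, rt
Reagents that add atoms: none
Why: Horner–Wadsworth–Emmons olefination under mild amine/LiCl conditions gives the (E)-2-methyl enoyl imide and tolerates the free secondary alcohol.

Step 7
Reactants: 11 (R)-4-benzyl-3-[(2E,6Z)-9-hydroxy-2,6,8-trimethyldeca-2,6-dienoyl]oxazolidin-2-one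
Product: 12 (R)-4-benzyl-3-[(2E,6Z)-2,6,8-trimethyl-9-oxodeca-2,6-dienoyl]oxazolidin-2-one
Conditions: Dess–Martin periodinane, NaHCO3, CH2Cl2, 0 °C
Reagents that add atoms: none
Why: Dess–Martin oxidation gives the methyl ketone under buffered, non-basic conditions that should leave the β,γ-unsaturated ketone unconjugated.

Step 8
Reactants: 12 (R)-4-benzyl-3-[(2E,6Z)-2,6,8-trimethyl-9-oxodeca-2,6-dienoyl]oxazolidin-2-one
Product: 14 (4aS,8aS)-4,7,8a-trimethyl-4a,5,6,8a-tetrahydronaphthalene-1,3(2H,4H)-dione, via Michael adduct 13 (not isolated)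
Conditions: LiN(SiMe3)2 (1.0 equiv), THF, −78 to 0 °C; then 1 M HCl
Reagents that add atoms: none
Why: The base removes the C10 proton (α to the C1 ketone and allylic to C8=C9) and the dienolate adds through C10 to C5 of the lithium-chelated s-cis enoyl imide (Michael addition, ring B); proton transfer from the C2 methyl to the imide enolate then gives the C2 enolate, which attacks the imide carbonyl C3 (Claisen-type C-acylation, ring A) and expels the oxazolidinone anion, which deprotonates the 1,3-dione and makes the sequence irreversible. The closest known reaction type is the Michael–Claisen annulation of ketones with α,β-unsaturated esters to cyclohexane-1,3-diones, run here within one chain. Ring B closes 6-exo-trig (enolate C=C exocyclic, the Z C8=C9 bond inside the ring) and ring A closes by a 6-exo-trig acyl substitution. C5 is set by the (R)-benzyl group, which shields one face of the chelated enoyl imide (sense assigned from the chelate model); C10 is set relative to C5 by the chair-like closure with the enoyl chain equatorial, and only the adduct with C1 and C4 gauche can close ring A, which should give the trans fusion (C10 methyl axial, anti to H5). The step needs enolization at C10 and not at C2 (secured by the extra allylic activation and enolate equilibration), attack of C2 on the exocyclic and not the ring carbonyl of the imide, and the Z geometry of C8=C9 (secured in step 3); C4 forms as a mixture that step 11 removes.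

Step 9
Reactants: 14 (4aS,8aS)-4,7,8a-trimethyl-4a,5,6,8a-tetrahydronaphthalene-1,3(2H,4H)-dione
Product: 15 3-methyl enol ether of 14 (C1 ketone kept)
Conditions: HC(OMe)3, MeOH, TsOH (cat.), rt
Reagents that add atoms: trimethyl orthoformate, COC(OC)OC
Why: Acid-catalysed enol etherification of the cyclic 1,3-dione should occur at the less hindered C3 carbonyl (next to C4–H) and not at C1 (next to quaternary C10), which fixes the position of the future carbonyl.

Step 10
Reactants: 15 3-methyl enol ether of 14
Product: 17 4-methyl-Δ1-3-ketone (C3=O and C1=C2; ring B Δ8), via allylic alcohol 16 (not isolated)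
Conditions: i-Bu2AlH, CH2Cl2, −78 °C; then 1 M HCl, THF, 0 °C to rt
Reagents that add atoms: water, O
Why: Stork–Danheiser sequence: 1,2-reduction of the vinylogous ester carbonyl (C1), then acid hydrolysis of the enol ether and dehydration, give the transposed enone with the carbonyl at C3.

Step 11
Reactants: 17 4-methyl-Δ1-3-ketone
Product: 18 4,4-dimethyl-Δ1-3-ketone (ring B Δ8 with C8 methyl)
Conditions: LiN(i-Pr)2, THF, −78 °C; then MeI, −78 to 0 °C
Reagents that add atoms: iodomethane, CI
Why: Kinetic α′-deprotonation of the enone (C4 is its only enolizable position) and methylation give the gem-dimethyl group and erase the uncontrolled C4 centre.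

Step 12
Reactants: 18 4,4-dimethyl-Δ1-3-ketone
Product: 19 9α-hydroxymethyl-8(14)-methylene decalin enone
Conditions: (CH2O)n, Me2AlCl, CH2Cl2, −78 to 0 °C; then 1 M HCl
Reagents that add atoms: formaldehyde, C=O
Why: Me2AlCl-promoted carbonyl-ene reaction of formaldehyde with the trisubstituted C8=C9 alkene: the enophile should bond to the less substituted C9 on the α-face, anti to the axial C10 methyl, with transfer of a C14 methyl hydrogen, which sets C9 and the exocyclic C8=C14 bond, while the electron-poor enone does not react.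

Step 13
Reactants: 19 9α-hydroxymethyl-8(14)-methylene decalin enone
Product: 20 9α-formyl-8(14)-methylene decalin enone
Conditions: Dess–Martin periodinane, NaHCO3, CH2Cl2, 0 °C
Reagents that add atoms: none
Why: Buffered Dess–Martin oxidation gives the β,γ-unsaturated aldehyde under conditions chosen to avoid epimerization at C9 and double-bond migration.

Step 14
Reactants: 21 3,5-dihydroxy-4-methylbenzoic acid
Product: 22 5,7-dihydroxy-6-methylisobenzofuran-1(3H)-one
Conditions: 37% aq. CH2O, conc. HCl, AcOH, 90 °C
Reagents that add atoms: formaldehyde, C=O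
Why: Acid-mediated ortho-hydroxymethylation of the benzoic acid followed by lactonization gives the phthalide; the two ortho positions are equivalent.

Step 15
Reactants: 20 9α-formyl-8(14)-methylene decalin enone; 22 5,7-dihydroxy-6-methylisobenzofuran-1(3H)-one
Product: 24 phthalide phenol joined to C11 at its C4 (future C12), via benzylic alcohol 23 (not isolated)
Conditions: 22, i-PrMgCl (2.0 equiv), THF/CH2Cl2, 0 °C; then 20, 0 °C to rt; then Et3SiH, CF3CO2H, CH2Cl2, −40 °C
Reagents that add atoms: none
Why: Ortho-hydroxyalkylation of the magnesium phenolate at the only unsubstituted ring carbon, then ionic hydrogenation of the ortho/para-hydroxybenzylic alcohol, gives the C11 methylene link; the low temperature is meant to spare the exocyclic alkene and C9.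

Step 16
Reactants: 24 phthalide phenol joined to C11
Product: 26 cage β-keto lactone (C17 ketone; ring A enone), via dienone 25 (not isolated)
Conditions: LiN(SiMe3)2 (2.1 equiv), toluene/THF, −78 to 0 °C; MeI; 1 M HCl; then toluene, 110 °C
Reagents that add atoms: iodomethane, CI
Why: Alkylative dearomatization of the resorcinol dianion at C12 (ortho to the 5-oxido, para to the 7-oxido group) gives the 6,6-disubstituted cyclohexa-2,4-dienone, whose diene C13=C18–C17=C15 adds to the tethered C8=C14 bond in an intramolecular Diels–Alder reaction; the α-oriented C9–C11 tether puts C13 on the α-face of C8, only the C12 epimer drawn can reach this geometry (methylation itself is not expected to be face-selective), and C18 is set by keto–enol equilibration of the β-keto lactone.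

Step 17
Reactants: 26 cage β-keto lactone
Product: 27 C17 alcohol (ring A still the carbocyclic Δ1-3-ketone)
Conditions: NaBH4, MeOH/CH2Cl2, −78 to −40 °C
Reagents that add atoms: none
Why: NaBH4 should reduce the activated C17 ketone in preference to the conjugated, neopentyl C3 enone and the C16 ketone flanked by two quaternary carbons; hydride is expected from the side of the C8–C14 bridge, anti to C20 on C18, giving the alcohol cis to C20.

Step 18
Reactants: 27 C17 alcohol
Product: 28 andilesin A
Conditions: m-CPBA, NaHCO3, CH2Cl2, 0 °C to rt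
Reagents that add atoms: 3-chloroperoxybenzoic acid, OOC(=O)c1cccc(Cl)c1
Why: Baeyer–Villiger oxidation: the tertiary C4 migrates in preference to the vinylic C2, which inserts oxygen between C3 and C4 and gives the α,β-unsaturated ε-lactone, while the hindered C16 ketone should not react.

**Compound list**

1 | 3-bromobut-1-yne (racemic) | CC(Br)C#C | starting material
2 | acetaldehyde | CC=O | starting material
3 | 3-methylpent-4-yn-2-ol (racemic, both diastereomers) | CC(O)C(C)C#C | intermediate
4 | 2-(2-bromoethyl)-1,3-dioxolane | BrCCC1OCCO1 | starting material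
5 | 7-(1,3-dioxolan-2-yl)-3-methylhept-4-yn-2-ol | CC(O)C(C)C#CCCC1OCCO1 | intermediate
6 | (Z)-7-(1,3-dioxolan-2-yl)-3,5-dimethylhept-4-en-2-ol | CC(O)C(C)/C=C(C)\CCC1OCCO1 | intermediate
7 | (Z)-7-hydroxy-4,6-dimethyloct-4-enal | CC(O)C(C)/C=C(C)\CCC=O | intermediate
8 | 2-(diethoxyphosphoryl)propanoic acid | CCOP(=O)(OCC)C(C)C(=O)O | starting material
9 | (R)-4-benzyloxazolidin-2-one | O=C1N[C@H](Cc2ccccc2)CO1 | starting material
10 | (R)-4-benzyl-3-[2-(diethoxyphosphoryl)propanoyl]oxazolidin-2-one | CCOP(=O)(OCC)C(C)C(=O)N1[C@H](Cc2ccccc2)COC1=O | intermediate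
11 | (R)-4-benzyl-3-[(2E,6Z)-9-hydroxy-2,6,8-trimethyldeca-2,6-dienoyl]oxazolidin-2-one | CC(O)C(C)/C=C(C)\CC/C=C(C)/C(=O)N1[C@H](Cc2ccccc2)COC1=O | intermediate
12 | (R)-4-benzyl-3-[(2E,6Z)-2,6,8-trimethyl-9-oxodeca-2,6-dienoyl]oxazolidin-2-one | CC(=O)C(C)/C=C(C)\CC/C=C(C)/C(=O)N1[C@H](Cc2ccccc2)COC1=O | intermediate
13 | Michael adduct: ring B closed, C10 bearing methyl and acetyl, C5 bearing the 2-propanoyl imide (drawn as the neutral keto imide) | CC(=O)[C@]1(C)C=C(C)CC[C@H]1C(C)C(=O)N1[C@H](Cc2ccccc2)COC1=O | intermediate
14 | (4aS,8aS)-4,7,8a-trimethyl-4a,5,6,8a-tetrahydronaphthalene-1,3(2H,4H)-dione (trans-fused; C4 epimers) | CC1C(=O)CC(=O)[C@@]2(C)[C@H]1CCC(C)=C2 | intermediate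
15 | 3-methoxy-4,7,8a-trimethyl-4a,5,6,8a-tetrahydronaphthalen-1(4H)-one (trans-fused; enol ether at C3, ketone at C1) | CC1C(OC)=CC(=O)[C@@]2(C)[C@H]1CCC(C)=C2 | intermediate
16 | C1 allylic alcohol from 15 (C1 and C4 epimers) | CC1C(OC)=CC(O)[C@@]2(C)[C@H]1CCC(C)=C2 | intermediate
17 | 1,4a,6-trimethyl-1,7,8,8a-tetrahydronaphthalen-2(4aH)-one (Δ1-3-ketone, Δ8; 4a-methyl and 8a-H trans; C4 epimers) | CC1C(=O)C=C[C@@]2(C)[C@H]1CCC(C)=C2 | intermediate
18 | 1,1,4a,6-tetramethyl-1,7,8,8a-tetrahydronaphthalen-2(4aH)-one (4a-methyl and 8a-H trans) | CC1(C)C(=O)C=C[C@@]2(C)[C@H]1CCC(C)=C2 | intermediate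
19 | 5-(hydroxymethyl)-1,1,4a-trimethyl-6-methylene-4a,5,6,7,8,8a-hexahydronaphthalen-2(1H)-one (CH2OH α, trans to the 4a-methyl) | CC1(C)C(=O)C=C[C@@]2(C)[C@H]1CCC(=C)[C@H]2CO | intermediate
20 | corresponding 5-carbaldehyde (CHO α) | CC1(C)C(=O)C=C[C@@]2(C)[C@H]1CCC(=C)[C@H]2C=O | intermediate
21 | 3,5-dihydroxy-4-methylbenzoic acid | Cc1c(O)cc(cc1O)C(=O)O | starting material
22 | 5,7-dihydroxy-6-methylisobenzofuran-1(3H)-one | O=C1OCc2cc(O)c(C)c(O)c12 | intermediate
23 | benzylic alcohol: C11 carbinol between C9 and C4 of the phthalide (C11 epimers) | CC1(C)C(=O)C=C[C@@]2(C)[C@H]1CCC(=C)[C@H]2C(O)c1c(O)c(C)c(O)c2C(=O)OCc12 | intermediate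
24 | 4-(decalinylmethyl)-5,7-dihydroxy-6-methylphthalide (C11 methylene on the α-face of C9) | CC1(C)C(=O)C=C[C@@]2(C)[C@H]1CCC(=C)[C@H]2Cc1c(O)c(C)c(O)c2C(=O)OCc12 | intermediate
25 | dearomatized dienone: C12 bearing methyl and C11, C16 ketone, C15=C17(OH) and C18=C13 diene, lactone intact | CC1(C)C(=O)C=C[C@@]2(C)[C@H]1CCC(=C)[C@H]2C[C@@]1(C)C(=O)C(C)=C(O)C2=C1COC2=O | intermediate
26 | cage β-keto lactone: target skeleton with ring A as the carbocyclic Δ1-3-ketone and C17 as a ketone | CC1(C)C(=O)C=C[C@@]2(C)[C@H]1CC[C@]13C[C@]4(C)C(=O)[C@](C)(C[C@@H]21)[C@]31COC(=O)[C@H]1C4=O | intermediate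
27 | C17 alcohol with ring A as the carbocyclic Δ1-3-ketone (OH cis to C20) | CC1(C)C(=O)C=C[C@@]2(C)[C@H]1CC[C@]13C[C@]4(C)C(=O)[C@](C)(C[C@@H]21)[C@]31COC(=O)[C@H]1[C@H]4O | intermediate
28 | andilesin A | CC1(C)OC(=O)C=C[C@@]2(C)[C@H]1CC[C@]13C[C@]4(C)C(=O)[C@](C)(C[C@@H]21)[C@]31COC(=O)[C@H]1[C@H]4O | target

**Count and risks**

Total step count: 18. Longest linear sequence: 16 (steps 1–4, 6–13, 15–18).

Risk 1, step 16. The methylation may go to C15 (between the two oxygens) or to oxygen instead of C12, and it has no facial control at C12, so at best half of the dienone can cyclize; the cycloaddition must also pass through a boat-like ring B. The fallback sets out from 24 and returns at 26. The non-chelated 5-OH is silylated selectively (t-BuMe2SiCl, imidazole) to the 5-O-silyl ether F1. The chelated 7-OH is then acylated (t-BuCOCl, Et3N, DMAP) to the silyl ether pivalate F2, and HF·pyridine gives the 7-O-pivalate phenol F3. The single phenolate of F3 (LiN(SiMe3)2, 1.05 equiv, toluene), with C15 now flanked by the bulky ester, is C-methylated at C12 to the dienone pivalate F4. Heating gives the Diels–Alder adduct as the C17 enol pivalate F5, and K2CO3 in MeOH cleaves the enol ester to 26.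

Risk 2, step 8. The facial selectivity of the Michael addition may be poor or opposite to the chelate model, the cis-fused dione may form, or the base may cleave the imide. The fallback sets out from 7 and returns at 17. Wittig olefination of 7 with ethyl 2-(triphenylphosphoranylidene)propanoate gives the hydroxy ester F6, and Dess–Martin oxidation gives the keto ester F7. t-BuOK in THF/t-BuOH effects the same Michael–Claisen closure and gives the dione as a racemate, that is 14 together with its antipode F8. Enol etherification with (1R,2S,5R)-menthol in place of methanol gives diastereomeric ethers, from which the menthyl enol ether F9 derived from 14 is separated. The conditions of step 10 convert F9 into 17.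

Risk 3, step 15. Aldehyde 20 may epimerize at C9 or move its double bond into conjugation under the basic magnesium phenolate, and the exocyclic alkene may be reduced during ionic hydrogenation. The fallback sets out from 19 and returns at 24. I2, PPh3 and imidazole convert 19 into the primary iodide F10. Separately, 22 is brominated at its only free ring position with N-bromosuccinimide to the bromophenol F11 and acetylated (Ac2O, pyridine) to the bromo diacetate F12. F10 is turned into the alkylzinc iodide (Zn, LiCl, THF) and cross-coupled with F12 (Pd(OAc)2, CPhos; Negishi coupling) to the coupled diacetate F13. K2CO3 in MeOH gives 24.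

**Further compounds**

F1 | step 16 | 5-O-(tert-butyldimethylsilyl) ether of 24 | CC1(C)C(=O)C=C[C@@]2(C)[C@H]1CCC(=C)[C@H]2Cc1c(O[Si](C)(C)C(C)(C)C)c(C)c(O)c2C(=O)OCc12
F2 | step 16 | 5-O-silyl ether 7-O-pivalate of 24 | CC1(C)C(=O)C=C[C@@]2(C)[C@H]1CCC(=C)[C@H]2Cc1c(O[Si](C)(C)C(C)(C)C)c(C)c(OC(=O)C(C)(C)C)c2C(=O)OCc12
F3 | step 16 | 7-O-pivalate of 24 (5-OH free) | CC1(C)C(=O)C=C[C@@]2(C)[C@H]1CCC(=C)[C@H]2Cc1c(O)c(C)c(OC(=O)C(C)(C)C)c2C(=O)OCc12
F4 | step 16 | C12-methylated dienone with C17 enol pivalate | CC1(C)C(=O)C=C[C@@]2(C)[C@H]1CCC(=C)[C@H]2C[C@@]1(C)C(=O)C(C)=C(OC(=O)C(C)(C)C)C2=C1COC2=O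
F5 | step 16 | Diels–Alder adduct as C17 enol pivalate (C17=C18) | CC1(C)C(=O)C=C[C@@]2(C)[C@H]1CC[C@]13C[C@]4(C)C(=O)[C@](C)(C[C@@H]21)[C@]31COC(=O)C1=C4OC(=O)C(C)(C)C
F6 | step 8 | ethyl (2E,6Z)-9-hydroxy-2,6,8-trimethyldeca-2,6-dienoate | CC(O)C(C)/C=C(C)\CC/C=C(C)/C(=O)OCC
F7 | step 8 | ethyl (2E,6Z)-2,6,8-trimethyl-9-oxodeca-2,6-dienoate | CC(=O)C(C)/C=C(C)\CC/C=C(C)/C(=O)OCC
F8 | step 8 | antipode of 14 (second component of the racemate) | CC1C(=O)CC(=O)[C@]2(C)[C@@H]1CCC(C)=C2
F9 | step 8 | (1R,2S,5R)-menthyl enol ether of 14 at C3 | CC1C(O[C@@H]2C[C@H](C)CC[C@H]2C(C)C)=CC(=O)[C@@]2(C)[C@H]1CCC(C)=C2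
F10 | step 15 | 9α-iodomethyl-8(14)-methylene decalin enone | CC1(C)C(=O)C=C[C@@]2(C)[C@H]1CCC(=C)[C@H]2CI
F11 | step 15 | 4-bromo-5,7-dihydroxy-6-methylisobenzofuran-1(3H)-one | O=C1OCc2c(Br)c(O)c(C)c(O)c12
F12 | step 15 | 4-bromo-6-methyl-1-oxo-1,3-dihydroisobenzofuran-5,7-diyl diacetate | O=C1OCc2c(Br)c(OC(C)=O)c(C)c(OC(C)=O)c12
F13 | step 15 | diacetate of 24 | CC1(C)C(=O)C=C[C@@]2(C)[C@H]1CCC(=C)[C@H]2Cc1c(OC(C)=O)c(C)c(OC(C)=O)c2C(=O)OCc12
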